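In birch, 14.0% of the starting material charged is read neither as open intermediate nor as target after 20.0 h, and two chemists at the blackboard quarrel over that gap.

| flask | starting material | partner | reagent | remark | time |
|---|---|---|---|---|---|
| alder | 0.020 M | 1 equiv | 0.47 equiv | run made earlier |  |
| birch | 0.020 M | 1 equiv | 1.7 equiv | run made earlier |  |
| maple | 0.020 M | 1 equiv | 6.9 equiv | run made earlier |  |
| teal | 0.020 M | 1.00 equiv | 0.400 equiv |  | 40 h |
| red | 0.020 M | 1.00 equiv | 0.800 equiv |  | 40 h |
| green | 0.020 M | 1.00 equiv | 1.50 equiv |  | 40 h |
| violet | 0.020 M | 1.00 equiv | 3.00 equiv |  | 40 h |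
| amber | 0.020 M | 1.00 equiv | 6.00 equiv |  | 40 h |

| run | time / h | open intermediate / % | target / % |
|---|---|---|---|
| alder | 2.00 | 40 | 0 |
| alder | 5.00 | 42 | 0 |
| alder | 10.0 | 42 | 0 |
| alder | 15.0 | 40 | 0 |
| alder | 20.0 | 40 | 1 |
| birch | 1.50 | 92 | 1 |
| birch | 3.00 | 93 | 4 |
| birch | 6.00 | 89 | 5 |
| birch | 10.0 | 83 | 13 |
| birch | 20.0 | 66 | 20 |
| maple | 4.00 | 84 | 17 |
| maple | 8.00 | 68 | 27 |
| maple | 12.0 | 58 | 33 |
| maple | 15.0 | 57 | 34 |
| maple | 20.0 | 52 | 31 |

(standard deviation of a reading: 1.5 percentage points)

- the earlier runs were read with a standard deviation of 1.5 percentage points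
- "hardly changes" means that all values lie within two and a half points (for a concentration: within two and a half percent of the largest)

- amount of open intermediate at the end, in percent of the starting material charged for teal, red, green, violet, amber, in this order
- the shape of the row from first to last (falls, then rises / rises, then falls / falls all the way / rises all the way / hardly changes)

The first chemist counts. Alder reads 42% of open intermediate on 0.47 equiv of reagent, which makes 0.894 of the charge per equiv, and its readings stay between 40% and 42% up to 20.0 h. So below one equiv, with reagent as the limiting reagent, the first chemist multiplies and parks the amount: 35.7% in teal and 71.5% in red, unchanged to the end.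

The second chemist, whose side I take, reads the birch gap as open intermediate lost in pairs, so that the loss per hour goes with the square of the amount. The pairing clock, a second-order rate constant on the scale of fractions of the charge, is the gap divided by the first amount, the last amount and the time: 0.0114 h⁻¹. Clock times amount times time gives the pairing number, and the end amount is the start amount divided by one plus that number.

Over 40 h, teal has a pairing number of 0.163 and ends at 30.7%, while red has 0.326 and ends at 53.9%. In powers of ten, red stands at −0.487. Alder between 5.00 h and 20.0 h stands at −1.14, a pairing number of 0.0718, which is a fall of 2.8 percentage points against a scatter of 1.5 points.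

Above one equiv, birch and maple also read target, 20% in birch at 20.0 h, so the clock run from birch's 93% gives green an upper estimate of 65.3%. My row rises, then falls.

The forecast, on the first chemist's side in saying “the intermediate just sits there”, gives 35%, 69%, 58%, 42%, 37% and rises, then falls.

    starting material + reagent → open intermediate (k = 0.0241 M⁻¹ s⁻¹)
    reagent + partner → second intermediate (k = 0.00110 M⁻¹ s⁻¹)
    open intermediate + second intermediate ⇌ target (K = 81.0 M⁻¹, k = 0.00117 M⁻¹ s⁻¹)
    2 open intermediate → homo product (k = 6.77 × 10⁻⁵ M⁻¹ s⁻¹)
    reagent + target → over-reaction product (k = 4.97 × 10⁻⁵ M⁻¹ s⁻¹)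

The flask gives 32.5%, 56.0%, 58.2%, 43.2%, 39.7%, shape rises, then falls. Red's 56.0% lies closer to the second chemist's 53.9% than to the first chemist's parked 71.5%. The first chemist keeps spans like alder's, whose pairing number of 0.0718 is smaller than red's 0.326. In teal at 0.423 h, homo product takes open intermediate 2.3 times as fast as the forward step to target. Run on to 400 h, the clock puts teal at 13.6%, and teal holds 15.3%.

(The data come from a simulation on assumed constants, and the scatter is random.)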